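Early in a run the catalyst charge showed at once: at 12.0 min Friday's run held 15.2 % of product and Thursday's 26.0 %, though the two differed in catalyst and nothing else.

the same everywhere: starting material 0.50 M

| charge | partner | catalyst | remark | time |
|---|---|---|---|---|
| Friday's | 1 M | 0.50 mM | run made earlier |  |
| Thursday's | 1 M | 0.75 mM | run made earlier |  |
| flask | 1.00 M | 1.0 mM |  | 1.0 h |

- Friday's (time / min: product / %): 12.0: 15.2; 25.0: 36.9; 40.0: 56.4; 50.0: 64.8; 60.0: 70.4
- Thursday's (time / min: product / %): 12.0: 26.0; 25.0: 52.2; 40.0: 70.9; 50.0: 78.7; 60.0: 84.2

(scatter of a reading: 0.5 percentage points)

- amount of product in percent of the starting material charged, at 3.0 min, 15 min and 1.0 h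



Friday's run at 60.0 min had a catalyst dose τ of 30.0 mM·min, τ being the catalyst concentration multiplied by the time. Thursday's run at 40.0 min had the same τ. They read 70.4 % and 70.9 %, with a scatter of 0.5 percentage points on each, so I put both runs on one curve of product against τ and bracketed the new flask on it.

At 3.0 min the new flask had τ = 3.00 mM·min, below the τ of every reading. I took the curve to bend upward there, so the straight line from the origin to Friday's first reading gave me a ceiling of 7.60 %. The line back through the first readings of the two runs gave a floor of 4.40 %.

At 15 min, τ = 15.0 mM·min lay where I read the curve as bending downward, so the chord between neighbouring readings gave a floor of 43.0 %. The earlier chord, carried forward, gave a ceiling of 44.7 %.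

At 1.0 h, τ = 60.0 mM·min lay beyond the readings, so the bracket ran from 84.2 % to 100 %. Inside that bracket I assumed that the unconverted share fell by the same factor over the next equal step of τ as over the last one, which gave my estimate, not a bound, of 91.6 %.

The forecast, 6 %, 43 % and 91.5 %, rested on the same curve: “So the rate is first order in catalyst.” Its first value stood inside my bracket, its second at the floor and its third beside my estimate.

The flask gave 5.61 %, 44.1 % and 91.1 %, each inside its bracket.

    starting material + catalyst ⇌ catalyst + intermediate (K = 0.920, k = 91.0 M⁻¹ min⁻¹)
    partner + catalyst + intermediate → catalyst + product (k = 200 M⁻² min⁻¹)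

At 0.500 h this flask had τ = 30.0 mM·min and held 70.9 % of product, beside Friday's 70.4 % at that τ, with its catalyst at 100 % of the charge. At 1.00 h this flask still held 5.82 % of starting material and 3.09 % of intermediate. Part of the shortfall of product was the way back from intermediate to starting material, acting together with the time allowed: without that reverse step this flask reached 98.2 % in the hour, and with it the flask reached 100 % at 10.0 h.

The readings were computed with made-up constants.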